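**Assumption:** the target has no stereocentres. The C(CH3)2 of the 1,1-dimethylallyl group and the chroman CMe2 are both achiral, and the trisubstituted prenyl alkenes have two identical methyls, so there is no E/Z issue. No stereocontrol is needed.

## Retrosynthetic overview
1. Disconnect the furan ring by Sonogashira coupling followed by 5-endo-dig phenoxide cyclisation. The partners are an o-iodophenol carrying a TBS group on the other ortho oxygen, which fixes the regiochemistry, and a terminal aryl alkyne. The last step is desilylation.
2. Left half: phloroglucinol → mono-prenyl ether → **dearomative, desymmetrising Claisen rearrangement (key step)** to the 1,1-dimethylallyl (reverse-prenyl) triol → mono-TBS → iodination.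
3. Right half: 3,5-dihydroxybenzaldehyde → symmetrical 2,6-bis-C-prenylation → desymmetrising mono-hydroalkoxylation to the 2,2-dimethylchroman → Ohira–Bestmann alkyne.
4. Ring-formation order: chroman ring (Step 6), then furan ring (Step 8). The cyclohexadienone dearomatised intermediate is transient, inside Step 2.

## Route

**Step 1**
Reactants: 1 phloroglucinol (benzene-1,3,5-triol); 2 prenyl bromide
Product: 3 5-[(3-methylbut-2-en-1-yl)oxy]benzene-1,3-diol
Conditions: K2CO3 (1 equiv), acetone, rt, 16 h; phloroglucinol used in 3-fold excess over 2
Reagents that add atoms: prenyl bromide, CC(C)=CCBr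
Why: Williamson O-alkylation of the mono-phenoxide in aprotic acetone favours O- over C-alkylation. Excess phloroglucinol suppresses bis-ether formation, and the mono-ether is a mirror-symmetric precursor for Step 2.

**Step 2 (key step)**
Reactants: 3
Product: 4 2-(2-methylbut-3-en-2-yl)benzene-1,3,5-triol
Conditions: BCl3 (5 equiv), CH2Cl2, –78 → –20 °C, 2 h; quench with cold aq. NaHCO3
Reagents that add atoms: none
Why: aromatic Claisen rearrangement. Proposed new method: BCl3 converts the three free OH groups into ArOBCl2 in situ. The remaining ether oxygen binds BCl3 and the [3,3] shift proceeds at low temperature through a chair transition state. This forms the C–C(Me)2 bond at the γ-carbon of the prenyl group, which gives the tertiary (reverse-prenyl) centre, and avoids ionisation to the prenyl cation that would give normal prenyl. The intermediate is a dearomatised 6-H-6-tert-alkyl-cyclohexadienone, which re-aromatises at once; phloroglucinol enolises readily, which favours this. The two ortho carbons are homotopic, so one product forms. The closest known reaction is BCl3-promoted Claisen rearrangement of aryl prenyl ethers. No stereocentre forms.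

**Step 3**
Reactants: 4
Product: 5 5-(tert-butyldimethylsilyloxy)-2-(2-methylbut-3-en-2-yl)benzene-1,3-diol
Conditions: TBSCl (1.05 equiv), imidazole (2.2 equiv), DMF, 0 °C, 1 h
Reagents that add atoms: TBSCl, CC(C)(C)[Si](C)(C)Cl
Why: silylation is selective for the OH at C5, which is flanked by two aromatic C–H. The other two OH groups sit next to the quaternary tert-alkyl group and are much more hindered. This protecting group later blocks the wrong-side furan closure.

**Step 4**
Reactants: 5
Product: 6 5-(tert-butyldimethylsilyloxy)-4-iodo-2-(2-methylbut-3-en-2-yl)benzene-1,3-diol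
Conditions: NIS (1.0 equiv), MeCN, 0 °C, dark, 30 min
Reagents that add atoms: NIS, O=C1CCC(=O)N1I
Why: electrophilic aromatic iodination ortho/para to the OH and OTBS groups. C4 and C6 of 5 are mirror-equivalent, so a single regioisomer forms. The iodide ends up flanked by one free OH (the one next to the tert-alkyl carbon, which becomes O1 of the furan) and by OTBS.

**Step 5**
Reactants: 7 3,5-dihydroxybenzaldehyde; 2 prenyl bromide
Product: 8 3,5-dihydroxy-2,6-bis(3-methylbut-2-en-1-yl)benzaldehyde
Conditions: prenyl bromide (2.4 equiv), NaOH (3 equiv), H2O, 0 °C → rt, 12 h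
Reagents that add atoms: prenyl bromide, CC(C)=CCBr
Why: C-alkylation of the resorcinol dianion in water. The positions ortho to CHO are ortho/para-activated by the phenoxides, and the position between the two OH groups is the hindered one, as in resorcinol. The two prenylated carbons are symmetry-equivalent, so the 2,6-bis-prenyl product is a symmetric precursor for Step 6.

**Step 6**
Reactants: 8
Product: 9 7-hydroxy-2,2-dimethyl-6-(3-methylbut-2-en-1-yl)chromane-5-carbaldehyde
Conditions: p-TsOH·H2O (0.3 equiv), toluene, 50 °C; stop at about 50% conversion and recycle 8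
Reagents that add atoms: none
Why: Markovnikov protonation of one prenyl alkene gives the tertiary cation, which is trapped by the adjacent phenol in a 6-exo closure (intramolecular hydroalkoxylation) to the 2,2-dimethylchroman. The two prenyl/OH pairs are identical, so this step breaks the symmetry of 8; the outcome is statistical, and the mono-chroman is separated from the bis-chroman.

**Step 7**
Reactants: 9
Product: 10 5-ethynyl-2,2-dimethyl-6-(3-methylbut-2-en-1-yl)chroman-7-ol
Conditions: Bestmann–Ohira reagent (1.5 equiv), K2CO3 (3 equiv), MeOH, 0 °C → rt, 12 h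
Reagents that add atoms: dimethyl (1-diazo-2-oxopropyl)phosphonate, COP(=O)(OC)C(=[N+]=[N-])C(C)=O
Why: Seyferth–Gilbert homologation (Ohira–Bestmann variant) converts the ArCHO to ArC≡CH under mild base. The free phenol and the alkene are inert, and the di-ortho-substituted aldehyde is still reactive.

**Step 8**
Reactants: 6; 10
Product: 11 TBS-protected benzofuran, 2-[7-hydroxy-2,2-dimethyl-6-prenylchroman-5-yl]-4-(TBSO)-7-(2-methylbut-3-en-2-yl)benzofuran-6-ol
Conditions: PdCl2(PPh3)2 (5 mol%), CuI (10 mol%), Et3N (5 equiv), DMF, 80 °C, 12 h
Reagents that add atoms: none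
Why: Sonogashira coupling gives the 2-alkynylphenol, and Cu/amine-promoted 5-endo-dig cyclisation of the phenoxide follows. Only the OH ortho to the C–I carbon can close, because the other ortho oxygen is OTBS. This forces the 7-(1,1-dimethylallyl) regiochemistry.

**Step 9**
Reactants: 11
Product: 12 Artopetelin C
Conditions: TBAF (1.5 equiv), AcOH (1.5 equiv), THF, 0 °C, 30 min
Reagents that add atoms: none
Why: fluoride-mediated cleavage of the aryl TBS ether. The AcOH buffer protects the polyphenol, and the alkenes, chroman and benzofuran are unaffected.

## Compound list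
1 | phloroglucinol | Oc1cc(O)cc(O)c1 | starting material
2 | prenyl bromide (1-bromo-3-methylbut-2-ene) | CC(C)=CCBr | starting material
3 | 5-(prenyloxy)benzene-1,3-diol | CC(C)=CCOc1cc(O)cc(O)c1 | intermediate
4 | 2-(2-methylbut-3-en-2-yl)benzene-1,3,5-triol | C=CC(C)(C)c1c(O)cc(O)cc1O | intermediate
5 | 5-(TBSO)-2-(2-methylbut-3-en-2-yl)benzene-1,3-diol | C=CC(C)(C)c1c(O)cc(O[Si](C)(C)C(C)(C)C)cc1O | intermediate
6 | 5-(TBSO)-4-iodo-2-(2-methylbut-3-en-2-yl)benzene-1,3-diol | C=CC(C)(C)c1c(O)cc(O[Si](C)(C)C(C)(C)C)c(I)c1O | intermediate
7 | 3,5-dihydroxybenzaldehyde | O=Cc1cc(O)cc(O)c1 | starting material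
8 | 3,5-dihydroxy-2,6-bis(3-methylbut-2-en-1-yl)benzaldehyde | O=Cc1c(CC=C(C)C)c(O)cc(O)c1CC=C(C)C | intermediate
9 | 7-hydroxy-2,2-dimethyl-6-prenylchromane-5-carbaldehyde | O=Cc1c(CC=C(C)C)c(O)cc2OC(C)(C)CCc12 | intermediate
10 | 5-ethynyl-2,2-dimethyl-6-prenylchroman-7-ol | C#Cc1c(CC=C(C)C)c(O)cc2OC(C)(C)CCc12 | intermediate
11 | TBS-protected benzofuran | C=CC(C)(C)c1c(O)cc(O[Si](C)(C)C(C)(C)C)c2cc(-c3c(CC=C(C)C)c(O)cc4c3CCC(C)(C)O4)oc12 | intermediate
12 | Artopetelin C (achiral) | C=CC(C)(C)c1c(O)cc(O)c2cc(-c3c(CC=C(C)C)c(O)cc4c3CCC(C)(C)O4)oc12 | target

## Totals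
Total steps: 9. Longest linear sequence: 6 (1 → 3 → 4 → 5 → 6 → 11 → 12).

## Three steps most likely to fail
1. **Step 2 (Claisen on the free triol ether).** BCl3 may ionise the prenyl ether, giving normal C-prenyl or chroman by-products instead of the tertiary centre.
   Fallback: install the reverse prenyl group by Nicholas-type tert-propargylation of phloroglucinol (2-methylbut-3-yn-2-ol–Co2(CO)6, BF3), CAN decomplexation and Lindlar hydrogenation to the vinyl group, then continue from 4.
2. **Step 5 (regioselective bis-C-prenylation, C- versus O-alkylation).** The product may contain the 4-prenyl isomer or O-prenyl ethers.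
   Fallback: make the chroman by propargyl Claisen. Mono-O-(1,1-dimethylpropargyl)ation of 7, thermal Claisen and 6π-cyclisation (the meta-CHO directs ortho to itself) give the 5-formyl-2,2-dimethylchromene, which is hydrogenated to 9's chroman core. The prenyl group is then added to the phenoxide in a separate step.
3. **Step 8 (Sonogashira of a di-ortho-substituted iodide with a hindered aryl alkyne).** Coupling may be sluggish and the alkyne may homocouple.
   Fallback: Castro–Stephens coupling. Pre-form the copper acetylide of 10 and heat with 6 in pyridine at reflux; this gives the 2-arylbenzofuran directly by Cu-mediated coupling and cyclisation, without Pd.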